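## Retrosynthetic overview
1. The last bond, alkenyl CH to the ketone α-carbon, comes from a stereospecific pinacol-type 1,2-alkenyl shift onto an (S)-lactate-derived mesylate (inversion). The alkenyl metal comes from methylalumination of a ring alkyne.
2. The cyclohexadiene is formed second. A gold-triggered cyclopropanation gives a bicyclo[3.1.0]hexyl carbene, which undergoes five-to-six ring expansion, followed by an exo-to-endo alkene shift.
3. The quaternary carbon is set by propargylation of the pyrone-stabilised carbanion, steered by the neighbouring stereocentre through A(1,3) strain.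
4. That neighbouring stereocentre comes from a copper-catalysed asymmetric propargylic alkylation of the pentan-3-one enamine with a skipped diynyl acetate. The free alkyne becomes isopropenyl and the silylated alkyne is kept for line 1.
5. The pyrone ring is formed first, from a silyl enol ether and methylmalonyl dichloride, followed by O-methylation.

Assumption: the (R)-ligand in step 4 is taken to give the (S)-centre. If the sense is opposite, the other ligand enantiomer is used.

## Route

Step 1
Reactants: 1 3-(trimethylsilyl)prop-2-ynal; 2 ethynylmagnesium bromide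
Product: 3 rac-1-(trimethylsilyl)penta-1,4-diyn-3-ol
Conditions: THF, −78 to 0 °C; H2O
Reagents that add atoms: none
Why: Grignard 1,2-addition to the aldehyde; the racemic carbinol centre is erased by ionisation in step 4.

Step 2
Reactants: 3 rac-1-(trimethylsilyl)penta-1,4-diyn-3-ol
Product: 4 rac-1-(trimethylsilyl)penta-1,4-diyn-3-yl acetate
Conditions: Ac2O, Et3N, DMAP (cat.), CH2Cl2, 0 °C
Reagents that add atoms: acetic anhydride CC(=O)OC(C)=O
Why: DMAP-catalysed O-acylation installs the leaving group needed for propargylic substitution.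

Step 3
Reactants: 5 pentan-3-one
Product: 6 1-(pent-2-en-3-yl)pyrrolidine
Conditions: pyrrolidine, TsOH (cat.), toluene, reflux, Dean–Stark
Reagents that add atoms: pyrrolidine C1CCNC1
Why: Stork enamine formation with azeotropic removal of water gives a neutral carbon nucleophile.

Step 4
Reactants: 4 rac-1-(trimethylsilyl)penta-1,4-diyn-3-yl acetate; 6 1-(pent-2-en-3-yl)pyrrolidine
Product: 8 (5S)-5-ethynyl-4-methyl-7-(trimethylsilyl)hept-6-yn-3-one (C4 epimers), via iminium acetate 7 (not isolated)
Conditions: Cu(MeCN)4BF4 (5 mol %), (R)-Cl-MeO-BIPHEP (6 mol %), i-Pr2NEt, MeOH, −20 °C; H2O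
Reagents that add atoms: water O
Why: Asymmetric propargylic substitution with monovalent copper, in which only the free alkyne forms the copper allenylidene, the enamine attacks its γ-carbon inside the chiral pocket to set C5 as S, the silyl cap shields the remote alkyne carbon, and the C4 centre is erased in step 9.

Step 5
Reactants: 8 (5S)-5-ethynyl-4-methyl-7-(trimethylsilyl)hept-6-yn-3-one
Product: 9 {[(2Z,5S)-5-ethynyl-4-methyl-7-(trimethylsilyl)hept-2-en-6-yn-3-yl]oxy}trimethylsilane
Conditions: TMSOTf, Et3N, CH2Cl2, 0 °C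
Reagents that add atoms: trimethylsilyl triflate C[Si](C)(C)OS(=O)(=O)C(F)(F)F
Why: Soft enolisation to the silyl enol ether removes a proton from the unhindered ethyl CH2 and leaves the terminal alkyne untouched.

Step 6
Reactants: 9 the silyl enol ether; 10 2-methylpropanedioyl dichloride
Product: 11 6-[(3S)-3-ethynyl-5-(trimethylsilyl)pent-4-yn-2-yl]-4-hydroxy-3,5-dimethyl-2H-pyran-2-one
Conditions: Et2O, −78 to 23 °C
Reagents that add atoms: none
Why: 4-Hydroxy-2-pyranone annulation, in which C-acylation of the enol silane is followed by lactonisation of the enol oxygen onto the second acid chloride.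

Step 7
Reactants: 11 the 4-hydroxy-2-pyranone
Product: 12 6-[(3S)-3-ethynyl-5-(trimethylsilyl)pent-4-yn-2-yl]-2-methoxy-3,5-dimethyl-4H-pyran-4-one
Conditions: MeOTf, CH2Cl2, 23 °C; aq. NaHCO3 wash
Reagents that add atoms: methyl triflate COS(=O)(=O)C(F)(F)F
Why: Regioselective O-methylation, in which the hard methylating agent alkylates the lactone carbonyl oxygen and loss of the 4-OH proton from the pyrylium gives the 2-methoxy-4-pyranone.

Step 8
Reactants: 12 the diynyl methoxypyranone
Product: 14 2-methoxy-3,5-dimethyl-6-[(3S)-3-(prop-1-en-2-yl)-5-(trimethylsilyl)pent-4-yn-2-yl]-4H-pyran-4-one, via alkenyl(dimethyl)alane 13 (not isolated)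
Conditions: Me3Al (4 equiv), Cp2ZrCl2 (0.25 equiv), CH2Cl2, 0 to 23 °C; H2O, 0 °C
Reagents that add atoms: trimethylaluminium C[Al](C)C
Why: Negishi zirconium-catalysed methylalumination places methyl on the internal carbon of the terminal alkyne (the silylated alkyne reacts far more slowly), and protonolysis gives the isopropenyl group.

Step 9
Reactants: 14 the isopropenyl pyranone; 15 3-bromoprop-1-yne
Product: 16 2-methoxy-3,5-dimethyl-6-[(4S,5R)-4-methyl-5-(prop-1-en-2-yl)-7-(trimethylsilyl)hepta-1,6-diyn-4-yl]-4H-pyran-4-one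
Conditions: LiHMDS, THF–DMPU, −78 °C; 15, −78 to −20 °C
Reagents that add atoms: none
Why: C-alkylation of the vinylogous pyranone enolate, in which A(1,3) strain holds the C5–H in the plane of the exocyclic C=C so the bromide enters anti to the bulky isopropenyl (on the side of the thin alkynyl) and sets the quaternary centre as S; the minor epimer is removed by chromatography.

Step 10
Reactants: 16 the 1,6-enyne
Product: 18 2-methoxy-3,5-dimethyl-6-{(1S,6R)-1,3,5-trimethyl-6-[(trimethylsilyl)ethynyl]cyclohexa-2,4-dien-1-yl}-4H-pyran-4-one, via exocyclic methylene diene 17 (not isolated)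
Conditions: [(t-Bu)2P(biphenyl-2-yl)]Au(NCMe)SbF6 (3 mol %), CH2Cl2, 23 °C; then TsOH·H2O (3 mol %), 0 °C, short contact
Reagents that add atoms: none
Why: Proposed new method: monovalent gold activates the terminal alkyne and the isopropenyl CH2 closes 5-exo-dig to a 1-methylbicyclo[3.1.0]hexane carrying an exocyclic gold carbene; the internal cyclopropane bond then breaks (cyclopropylcarbinyl ring expansion, five to six) because this gives a tertiary cation, loss of the ring CH2 proton and protodeauration give 17, and a catalytic acid relay moves the exocyclic alkene into the ring by removing the pseudoaxial C2–H rather than the poorly aligned pseudoequatorial C6–H; both stereocentres are spectators, and the closest known type is the gold-catalysed endo-type cycloisomerisation of 1,6-enynes bearing 1,1-disubstituted alkenes, not yet shown with a pyranone-bearing quaternary tether or coupled to this relay.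

Step 11
Reactants: 18 the silylated ring alkyne
Product: 19 6-[(1S,6R)-6-ethynyl-1,3,5-trimethylcyclohexa-2,4-dien-1-yl]-2-methoxy-3,5-dimethyl-4H-pyran-4-one
Conditions: K2CO3 (cat.), MeOH, 0 °C
Reagents that add atoms: none
Why: Base-catalysed protiodesilylation of the alkynylsilane, which leaves the diene and pyranone untouched.

Step 12
Reactants: 20 ethyl (2S)-2-hydroxypropanoate
Product: 21 (2S)-2-hydroxy-N-methoxy-N-methylpropanamide
Conditions: MeNH(OMe)·HCl, i-PrMgCl, THF, −20 to 0 °C; H2O
Reagents that add atoms: N,O-dimethylhydroxylamine hydrochloride CNOC.Cl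
Why: Weinreb amide formation by aminolysis with the magnesium amide; the stereocentre is not touched.

Step 13
Reactants: 21 the Weinreb amide; 22 ethylmagnesium bromide
Product: 23 (2S)-2-hydroxypentan-3-one
Conditions: THF, 0 °C; H2O
Reagents that add atoms: none
Why: Weinreb ketone synthesis, in which the chelated tetrahedral intermediate prevents over-addition.

Step 14
Reactants: 23 (2S)-2-hydroxypentan-3-one
Product: 24 (2S)-3-oxopentan-2-yl methanesulfonate
Conditions: MsCl, Et3N, CH2Cl2, −30 °C
Reagents that add atoms: methanesulfonyl chloride CS(=O)(=O)Cl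
Why: O-sulfonylation with retention, run at low temperature to avoid enolisation of the α-centre.

Step 15
Reactants: 19 the ring alkyne; 24 (2S)-3-oxopentan-2-yl methanesulfonate
Product: 27 2-methoxy-3,5-dimethyl-6-{(1S,6R)-1,3,5-trimethyl-6-[(2E,4S)-4-methyl-5-oxohept-2-en-2-yl]cyclohexa-2,4-dien-1-yl}-4H-pyran-4-one, via alkenyl(dimethyl)alane 25 (not isolated), via dimethylaluminium alkoxide 26 (not isolated)
Conditions: Me3Al (3 equiv), Cp2ZrCl2 (0.25 equiv), CH2Cl2, 0 to 23 °C; volatiles off in vacuo; 24, CH2Cl2, −78 to 0 °C; H2O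
Reagents that add atoms: trimethylaluminium C[Al](C)C
Why: Proposed new method: syn methylalumination gives the (E)-alkenylalane 25, the activated chelating α-mesyloxy ketone binds aluminium and accepts the alkenyl group in preference to methyl, and the resulting alkoxide 26 is the species of an aluminium-promoted pinacol-type rearrangement, so the alkenyl group migrates 1,2 with retained E geometry and inversion at the mesylate carbon (S mesylate to S product), releasing the epimerisable β,γ-unsaturated ketone under non-basic conditions; the closest known types are Negishi carboalumination and the Suzuki–Tsuchihashi rearrangement of β-mesyloxy alcohols, which have not been merged in one flask.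

## Compound list
1 | 3-(trimethylsilyl)prop-2-ynal | C[Si](C)(C)C#CC=O | starting material
2 | ethynylmagnesium bromide | C#C[Mg]Br | starting material
3 | rac-1-(trimethylsilyl)penta-1,4-diyn-3-ol | C[Si](C)(C)C#CC(O)C#C | intermediate
4 | rac-1-(trimethylsilyl)penta-1,4-diyn-3-yl acetate | C[Si](C)(C)C#CC(OC(C)=O)C#C | intermediate
5 | pentan-3-one | CCC(=O)CC | starting material
6 | 1-(pent-2-en-3-yl)pyrrolidine | CCC(=CC)N1CCCC1 | intermediate
7 | 1-[(5S)-5-ethynyl-4-methyl-7-(trimethylsilyl)hept-6-yn-3-ylidene]pyrrolidinium acetate | C[Si](C)(C)C#C[C@H](C#C)C(C)C(CC)=[N+]1CCCC1.CC(=O)[O-] | intermediate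
8 | (5S)-5-ethynyl-4-methyl-7-(trimethylsilyl)hept-6-yn-3-one, C4 epimers | C[Si](C)(C)C#C[C@H](C#C)C(C)C(=O)CC | intermediate
9 | {[(2Z,5S)-5-ethynyl-4-methyl-7-(trimethylsilyl)hept-2-en-6-yn-3-yl]oxy}trimethylsilane | C[Si](C)(C)C#C[C@H](C#C)C(C)/C(O[Si](C)(C)C)=C/C | intermediate
10 | 2-methylpropanedioyl dichloride | CC(C(=O)Cl)C(=O)Cl | starting material
11 | 6-[(3S)-3-ethynyl-5-(trimethylsilyl)pent-4-yn-2-yl]-4-hydroxy-3,5-dimethyl-2H-pyran-2-one | C[Si](C)(C)C#C[C@H](C#C)C(C)C1=C(C)C(O)=C(C)C(=O)O1 | intermediate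
12 | 6-[(3S)-3-ethynyl-5-(trimethylsilyl)pent-4-yn-2-yl]-2-methoxy-3,5-dimethyl-4H-pyran-4-one | C[Si](C)(C)C#C[C@H](C#C)C(C)c1oc(OC)c(C)c(=O)c1C | intermediate
13 | (E)-alkenyl(dimethyl)alane from methylalumination of the free alkyne of 12 | C[Si](C)(C)C#C[C@H](/C(C)=C/[Al](C)C)C(C)c1oc(OC)c(C)c(=O)c1C | intermediate
14 | 2-methoxy-3,5-dimethyl-6-[(3S)-3-(prop-1-en-2-yl)-5-(trimethylsilyl)pent-4-yn-2-yl]-4H-pyran-4-one | C[Si](C)(C)C#C[C@H](C(C)=C)C(C)c1oc(OC)c(C)c(=O)c1C | intermediate
15 | 3-bromoprop-1-yne | C#CCBr | starting material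
16 | 2-methoxy-3,5-dimethyl-6-[(4S,5R)-4-methyl-5-(prop-1-en-2-yl)-7-(trimethylsilyl)hepta-1,6-diyn-4-yl]-4H-pyran-4-one | C[Si](C)(C)C#C[C@H](C(C)=C)[C@](C)(CC#C)c1oc(OC)c(C)c(=O)c1C | intermediate
17 | 6-{(1S,6R)-1,5-dimethyl-3-methylidene-6-[(trimethylsilyl)ethynyl]cyclohex-4-en-1-yl}-2-methoxy-3,5-dimethyl-4H-pyran-4-one | C[Si](C)(C)C#C[C@@H]1C(C)=CC(=C)C[C@]1(C)c1oc(OC)c(C)c(=O)c1C | intermediate
18 | 2-methoxy-3,5-dimethyl-6-{(1S,6R)-1,3,5-trimethyl-6-[(trimethylsilyl)ethynyl]cyclohexa-2,4-dien-1-yl}-4H-pyran-4-one | C[Si](C)(C)C#C[C@@H]1C(C)=CC(C)=C[C@]1(C)c1oc(OC)c(C)c(=O)c1C | intermediate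
19 | 6-[(1S,6R)-6-ethynyl-1,3,5-trimethylcyclohexa-2,4-dien-1-yl]-2-methoxy-3,5-dimethyl-4H-pyran-4-one | C#C[C@@H]1C(C)=CC(C)=C[C@]1(C)c1oc(OC)c(C)c(=O)c1C | intermediate
20 | ethyl (2S)-2-hydroxypropanoate | C[C@H](O)C(=O)OCC | starting material
21 | (2S)-2-hydroxy-N-methoxy-N-methylpropanamide | C[C@H](O)C(=O)N(C)OC | intermediate
22 | ethylmagnesium bromide | CC[Mg]Br | starting material
23 | (2S)-2-hydroxypentan-3-one | C[C@H](O)C(=O)CC | intermediate
24 | (2S)-3-oxopentan-2-yl methanesulfonate | C[C@H](OS(C)(=O)=O)C(=O)CC | intermediate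
25 | (E)-alkenyl(dimethyl)alane from 19, ring carbons configured as in 19 | C[Al](C)/C=C(\C)[C@@H]1C(C)=CC(C)=C[C@]1(C)c1oc(OC)c(C)c(=O)c1C | intermediate
26 | dimethylaluminium alkoxide of the adduct of 25 and 24 (carbinol epimers, mesylate carbon as in 24, ring as in 19) | CCC(O[Al](C)C)([C@H](C)OS(C)(=O)=O)/C=C(\C)[C@@H]1C(C)=CC(C)=C[C@]1(C)c1oc(OC)c(C)c(=O)c1C | intermediate
27 | 2-methoxy-3,5-dimethyl-6-{(1S,6R)-1,3,5-trimethyl-6-[(2E,4S)-4-methyl-5-oxohept-2-en-2-yl]cyclohexa-2,4-dien-1-yl}-4H-pyran-4-one | CCC(=O)[C@@H](C)/C=C(\C)[C@@H]1C(C)=CC(C)=C[C@]1(C)c1oc(OC)c(C)c(=O)c1C | target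

## Step count and risks
Total steps: 15. Longest linear sequence: 11 steps (1, 2, 4 to 11, 15).

**Step 4 (enantioselectivity or site of attack on the diynyl cation).** The fallback sets out from 3 and returns at 8.
- Claisen self-condensation of methyl propanoate (NaH, THF) gives methyl 2-methyl-3-oxopentanoate F1.
- DMAP-catalysed transesterification of F1 with alcohol 3 in refluxing toluene gives 1-(trimethylsilyl)penta-1,4-diyn-3-yl 2-methyl-3-oxopentanoate F2.
- The known copper-catalysed decarboxylative propargylic alkylation follows (Cu(MeCN)4BF4, chiral tridentate ketimine P,N,N ligand, Et3N, MeOH, 0 °C). It loses CO2 and recombines the enolate and allenylidene as a tight pair to give 8.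

**Step 10 (new; the exo-to-endo relay may drift to the diene conjugated to the alkyne).** The fallback sets out from 16 and returns at 18.
- Markovnikov hydration of the terminal alkyne (Hg(OTf)2 cat., MeCN–H2O) gives the methyl ketone, 2-methoxy-3,5-dimethyl-6-[(4S,5R)-4-methyl-2-oxo-5-(prop-1-en-2-yl)-7-(trimethylsilyl)hept-6-yn-4-yl]-4H-pyran-4-one F3.
- A Me2AlCl-promoted Prins-type closure of the isopropenyl CH2 onto the ketone (CH2Cl2, −78 °C) gives the tertiary alcohol with an exocyclic methylene, F4.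
- Acid-catalysed dehydration with the alkene shift (TsOH, benzene, 40 °C) gives 18.

**Step 15 (new; alkenyl versus methyl transfer, and pyranone-bound aluminium).** The fallback sets out from 19 and 23 and returns at 27.
- Carboalumination of 19 followed by I2 gives the (E)-alkenyl iodide F5.
- TBSCl and imidazole convert 23 into (2S)-2-(tert-butyldimethylsilyloxy)pentan-3-one F6.
- Iodine–magnesium exchange on F5 (i-PrMgCl·LiCl, −20 °C) and LaCl3·2LiCl-promoted addition to F6 give the silyl ether adduct F7.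
- HF·pyridine gives the diol F8.
- MsCl and pyridine at 0 °C mesylate only the secondary hydroxyl, giving the β-mesyloxy alcohol F9.
- The classical Et3Al-promoted 1,2-alkenyl shift (CH2Cl2, −78 °C) gives 27.

Further compounds
F1 | step 4 | methyl 2-methyl-3-oxopentanoate | CCC(=O)C(C)C(=O)OC
F2 | step 4 | 1-(trimethylsilyl)penta-1,4-diyn-3-yl 2-methyl-3-oxopentanoate | CCC(=O)C(C)C(=O)OC(C#C)C#C[Si](C)(C)C
F3 | step 10 | 2-methoxy-3,5-dimethyl-6-[(4S,5R)-4-methyl-2-oxo-5-(prop-1-en-2-yl)-7-(trimethylsilyl)hept-6-yn-4-yl]-4H-pyran-4-one | C[Si](C)(C)C#C[C@H](C(C)=C)[C@](C)(CC(C)=O)c1oc(OC)c(C)c(=O)c1C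
F4 | step 10 | 6-{3-hydroxy-1,3-dimethyl-5-methylidene-6-[(trimethylsilyl)ethynyl]cyclohexyl}-2-methoxy-3,5-dimethyl-4H-pyran-4-one, C1 and C6 as in 18, carbinol epimers | C[Si](C)(C)C#C[C@@H]1C(=C)CC(C)(O)C[C@]1(C)c1oc(OC)c(C)c(=O)c1C
F5 | step 15 | 6-{6-[(1E)-1-iodoprop-1-en-2-yl]-1,3,5-trimethylcyclohexa-2,4-dien-1-yl}-2-methoxy-3,5-dimethyl-4H-pyran-4-one, ring as in 19 | I/C=C(\C)[C@@H]1C(C)=CC(C)=C[C@]1(C)c1oc(OC)c(C)c(=O)c1C
F6 | step 15 | (2S)-2-(tert-butyldimethylsilyloxy)pentan-3-one | C[C@H](O[Si](C)(C)C(C)(C)C)C(=O)CC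
F7 | step 15 | tertiary alcohol from F5 and F6, silyl ether, carbinol epimers | CCC(O)([C@H](C)O[Si](C)(C)C(C)(C)C)/C=C(\C)[C@@H]1C(C)=CC(C)=C[C@]1(C)c1oc(OC)c(C)c(=O)c1C
F8 | step 15 | diol from F7 | CCC(O)([C@H](C)O)/C=C(\C)[C@@H]1C(C)=CC(C)=C[C@]1(C)c1oc(OC)c(C)c(=O)c1C
F9 | step 15 | β-mesyloxy tertiary alcohol from F8 | CCC(O)([C@H](C)OS(C)(=O)=O)/C=C(\C)[C@@H]1C(C)=CC(C)=C[C@]1(C)c1oc(OC)c(C)c(=O)c1C
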